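**Retrosynthetic overview**
1. The C8 prenyl comes last, by cross-metathesis of an 8-allyl group that arises from Claisen rearrangement of the 7-O-allyl ether; the ring-B chromene comes from a 4′-O-(1,1-dimethylpropargyl) ether.
2. The furan ring is closed by DDQ dehydrogenative C2–O bond formation from a 2′-hydroxyisoflavone.
3. The isoflavone comes from a chalcone by Tl(NO3)3 1,2-aryl shift; the chalcone comes from a Claisen–Schmidt aldol of acetophenone 4 with aldehyde 12 (key C–C bond, later C2–C3 of the pyranone).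
4. 4 comes from phloroacetophenone (mono-MOM, prenal annulation, hydrogenation); 12 comes from 2,4-dihydroxybenzaldehyde (benzylation, Dakin, MOM, bromination, formylation).
5. Ring order: ring-A dihydropyran → pyranone → furan → ring-B chromene.

Assumption: the target has no stereocentre (it is achiral), so no stereocontrolled step is needed and the constitution given is the whole task.
Naming: isoflavone locants are used (ring A C5–C8, ring B C1′–C6′); "DHP" is a 2,2-dimethyl-3,4-dihydro-2H-pyran fused to ring A with its O on C5 and its CH2 on C6; "coumaronochromone" is the isoflavone with an O bridge from C2′ to C2.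

**Step 1**
Reactants: 1 2,4,6-trihydroxyacetophenone
Product: 2 1-[2,6-dihydroxy-4-(methoxymethoxy)phenyl]ethanone
Conditions: MOMCl (1.05 equiv), iPr2NEt (1.1 equiv), THF, 0 °C → rt; chromatography
Reagents that add atoms: chloromethyl methyl ether, COCCl
Why: Williamson-type O-alkylation in which the 4-OH (para to the acetyl, not hydrogen-bonded, most acidic) reacts first, so one equivalent gives the mono-ether and the minor bis-ether is separated.

**Step 2**
Reactants: 2 1-[2,6-dihydroxy-4-(methoxymethoxy)phenyl]ethanone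
Product: 3 1-[7-hydroxy-5-(methoxymethoxy)-2,2-dimethyl-2H-chromen-8-yl]ethanone
Conditions: 3-methylbut-2-enal (1.3 equiv), ethylenediammonium diacetate (10 mol%), toluene, 110 °C
Reagents that add atoms: 3-methylbut-2-enal, CC(C)=CC=O
Why: Knoevenagel-type C-alkylation, dehydration to an o-quinone methide and oxa-6π electrocyclisation; because O-4 is blocked and C3/C5 are equivalent, the pyran can only close on the hydroxyl next to the acetyl.

**Step 3**
Reactants: 3 1-[7-hydroxy-5-(methoxymethoxy)-2,2-dimethyl-2H-chromen-8-yl]ethanone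
Product: 4 1-[7-hydroxy-5-(methoxymethoxy)-2,2-dimethylchroman-8-yl]ethanone
Conditions: H2 (1 atm), 10% Pd/C, EtOAc, rt
Reagents that add atoms: none
Why: Heterogeneous catalytic hydrogenation saturates the styrene-type chromene alkene while the chelated aryl ketone and the MOM acetal are untouched.

**Step 4**
Reactants: 5 2,4-dihydroxybenzaldehyde
Product: 6 2,4-bis(benzyloxy)benzaldehyde
Conditions: BnBr (2.3 equiv), K2CO3, DMF, 60 °C
Reagents that add atoms: benzyl bromide, BrCc1ccccc1
Why: Exhaustive Williamson etherification of both phenols with a reactive benzylic halide.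

**Step 5**
Reactants: 6 2,4-bis(benzyloxy)benzaldehyde
Product: 8 2,4-bis(benzyloxy)phenol, via aryl formate 7 (not isolated)
Conditions: mCPBA, CH2Cl2, 0 °C → rt; then K2CO3 (cat.), MeOH, rt
Reagents that add atoms: 3-chloroperoxybenzoic acid, OOC(=O)c1cccc(Cl)c1
Why: Baeyer–Villiger (Dakin-type) oxidation in which the electron-rich o,p-dialkoxyaryl group migrates to oxygen, followed by methanolysis of the formate.

**Step 6**
Reactants: 8 2,4-bis(benzyloxy)phenol
Product: 9 2,4-bis(benzyloxy)-1-(methoxymethoxy)benzene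
Conditions: MOMCl (1.3 equiv), iPr2NEt (1.5 equiv), CH2Cl2, 0 °C → rt
Reagents that add atoms: chloromethyl methyl ether, COCCl
Why: Williamson-type acetal formation on the only free phenol.

**Step 7**
Reactants: 9 2,4-bis(benzyloxy)-1-(methoxymethoxy)benzene
Product: 10 1,5-bis(benzyloxy)-2-bromo-4-(methoxymethoxy)benzene
Conditions: NBS (1.05 equiv), MeCN, 0 °C
Reagents that add atoms: N-bromosuccinimide, O=C1CCC(=O)N1Br
Why: Electrophilic aromatic bromination at the one position that is ortho to one benzyloxy group and para to the other, the usual site for 1,2,4-trialkoxybenzenes.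

**Step 8**
Reactants: 10 1,5-bis(benzyloxy)-2-bromo-4-(methoxymethoxy)benzene
Product: 12 2,4-bis(benzyloxy)-5-(methoxymethoxy)benzaldehyde, via aryllithium 11 (not isolated)
Conditions: n-BuLi (1.1 equiv), THF, −78 °C; DMF, −78 → 0 °C; H2O
Reagents that add atoms: N,N-dimethylformamide, CN(C)C=O
Why: Fast bromine–lithium exchange at −78 °C followed by Bouveault-type formylation, which avoids acidic formylation conditions that would endanger the MOM group.

**Step 9**
Reactants: 4 1-[7-hydroxy-5-(methoxymethoxy)-2,2-dimethylchroman-8-yl]ethanone and 12 2,4-bis(benzyloxy)-5-(methoxymethoxy)benzaldehyde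
Product: 14 (E)-3-[2,4-bis(benzyloxy)-5-(methoxymethoxy)phenyl]-1-[7-hydroxy-5-(methoxymethoxy)-2,2-dimethylchroman-8-yl]prop-2-en-1-one, via aldol adduct 13 (not isolated)
Conditions: KOH (50% aq), EtOH, rt, 36 h; then AcOH to pH 6, 0 °C
Reagents that add atoms: none
Why: Claisen–Schmidt crossed aldol condensation of the methyl ketone enolate with a non-enolisable aldehyde, where E1cB dehydration erases the carbinol stereocentre and gives the thermodynamically favoured E-enone.

**Step 10**
Reactants: 14 (E)-3-[2,4-bis(benzyloxy)-5-(methoxymethoxy)phenyl]-1-[7-hydroxy-5-(methoxymethoxy)-2,2-dimethylchroman-8-yl]prop-2-en-1-one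
Product: 16 2′,4′-bis(benzyloxy)-7,5′-dihydroxy-DHP-isoflavone, via dimethyl acetal 15 (not isolated)
Conditions: Tl(NO3)3·3H2O (1.2 equiv), MeOH, rt, 3 h; filter, aqueous work-up; then 10% HCl–MeOH, reflux, 2 h
Reagents that add atoms: none
Why: Oxidative 1,2-aryl migration of the chalcone (oxythallation, then shift of the electron-rich trialkoxyaryl group) gives the β-keto acetal, and acid then closes the pyranone with loss of methanol and removes both MOM groups, while the benzyl ethers and the chroman survive.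

**Step 11**
Reactants: 16 2′,4′-bis(benzyloxy)-7,5′-dihydroxy-DHP-isoflavone
Product: 17 2′,4′-bis(benzyloxy)-7,5′-bis(methoxymethoxy)-DHP-isoflavone
Conditions: MOMCl (3 equiv), iPr2NEt (4 equiv), CH2Cl2, 0 °C → rt
Reagents that add atoms: chloromethyl methyl ether, COCCl
Why: Non-selective Williamson-type protection of both free phenols, so that O-5′ stays masked (no hydroquinone) when the benzyl groups are later removed.

**Step 12**
Reactants: 17 2′,4′-bis(benzyloxy)-7,5′-bis(methoxymethoxy)-DHP-isoflavone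
Product: 18 2′,4′-dihydroxy-7,5′-bis(methoxymethoxy)-DHP-isoflavone
Conditions: H2 (1 atm), 10% Pd/C, EtOAc–MeOH, rt; stop after 2 equiv H2
Reagents that add atoms: none
Why: Catalytic hydrogenolysis of the two aryl benzyl ethers at a stage where no reducible alkene is present other than the deactivated pyranone C2=C3.

**Step 13**
Reactants: 18 2′,4′-dihydroxy-7,5′-bis(methoxymethoxy)-DHP-isoflavone
Product: 19 4′-hydroxy-7,5′-bis(methoxymethoxy)-DHP-coumaronochromone
Conditions: DDQ (1.2 equiv), dry 1,4-dioxane, rt → 50 °C, Ar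
Reagents that add atoms: none
Why: Dehydrogenative cyclisation of a 2′-hydroxyisoflavone, in which the 2′-OH adds to C2 and DDQ removes two hydrogens to give the aromatic furan, with the 5′-O-MOM group preventing quinone formation.

**Step 14**
Reactants: 19 4′-hydroxy-7,5′-bis(methoxymethoxy)-DHP-coumaronochromone
Product: 20 4′-O-(2-methylbut-3-yn-2-yl)-7,5′-bis(methoxymethoxy)-DHP-coumaronochromone
Conditions: 3-chloro-3-methylbut-1-yne (3 equiv), K2CO3, KI, CuI (10 mol%), acetone, reflux
Reagents that add atoms: 3-chloro-3-methylbut-1-yne, CC(C)(Cl)C#C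
Why: Copper-assisted O-alkylation of the only free phenol with a tertiary propargylic chloride.

**Step 15**
Reactants: 20 4′-O-(2-methylbut-3-yn-2-yl)-7,5′-bis(methoxymethoxy)-DHP-coumaronochromone
Product: 21 7,5′-bis(methoxymethoxy)-DHP-coumaronochromone with a 2,2-dimethyl-2H-pyran fused at C3′ (CH=) and C4′ (O)
Conditions: N,N-diethylaniline, 170 °C, Ar
Reagents that add atoms: none
Why: Aryl propargyl ether Claisen rearrangement, 1,5-hydrogen shift and oxa-6π electrocyclisation, which can only deliver the chromene to C3′ because the other ortho position (C5′) carries oxygen.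

**Step 16**
Reactants: 21 7,5′-bis(methoxymethoxy)-DHP-coumaronochromone with the ring-B chromene
Product: 22 7,5′-dihydroxy-DHP-coumaronochromone with the ring-B chromene
Conditions: 3 M HCl (aq)–MeOH–THF, 50 °C, 2 h
Reagents that add atoms: none
Why: Acid-catalysed acetal exchange removes both MOM groups under conditions that 2,2-dimethylchromenes tolerate.

**Step 17**
Reactants: 22 7,5′-dihydroxy-DHP-coumaronochromone with the ring-B chromene
Product: 23 7-O-allyl-5′-hydroxy-DHP-coumaronochromone with the ring-B chromene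
Conditions: allyl bromide (1.05 equiv), K2CO3 (1.0 equiv), DMF, 0 °C → rt
Reagents that add atoms: allyl bromide, C=CCBr
Why: Williamson etherification under mono-anion conditions, where the 7-OH (vinylogous acid para to the pyranone carbonyl, about 2–3 pKa units more acidic than the 5′-OH) is the one ionised and alkylated.

**Step 18**
Reactants: 23 7-O-allyl-5′-hydroxy-DHP-coumaronochromone with the ring-B chromene
Product: 24 8-allyl-7,5′-dihydroxy-DHP-coumaronochromone with the ring-B chromene
Conditions: N,N-diethylaniline, 200 °C, sealed tube, Ar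
Reagents that add atoms: none
Why: Aromatic Claisen [3,3] rearrangement to C8, the only ortho position bearing hydrogen (C6 carries the pyran CH2), followed by tautomerisation to the phenol.

**Step 19**
Reactants: 24 8-allyl-7,5′-dihydroxy-DHP-coumaronochromone with the ring-B chromene
Product: 25 target CNP0081330.0 (8-prenyl-7,5′-dihydroxy-DHP-coumaronochromone with the ring-B chromene)
Conditions: 2-methylbut-2-ene (large excess), second-generation Grubbs catalyst (H2IMes)(PCy3)Cl2Ru=CHPh (5 mol%), CH2Cl2, 40 °C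
Reagents that add atoms: 2-methylbut-2-ene, CC=C(C)C
Why: Olefin cross-metathesis turns the terminal allyl group into the trisubstituted prenyl group, while the cyclic cis-alkene of the chromene next to a quaternary carbon does not take part and no stereocentre is created.

**Compound list**
1 | 2,4,6-trihydroxyacetophenone | CC(=O)c1c(O)cc(O)cc1O | starting material
2 | 1-[2,6-dihydroxy-4-(methoxymethoxy)phenyl]ethanone | CC(=O)c1c(O)cc(OCOC)cc1O | intermediate
3 | 1-[7-hydroxy-5-(methoxymethoxy)-2,2-dimethyl-2H-chromen-8-yl]ethanone | CC(=O)c1c(O)cc(OCOC)c2C=CC(C)(C)Oc12 | intermediate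
4 | 1-[7-hydroxy-5-(methoxymethoxy)-2,2-dimethylchroman-8-yl]ethanone | CC(=O)c1c(O)cc(OCOC)c2CCC(C)(C)Oc12 | intermediate
5 | 2,4-dihydroxybenzaldehyde | O=Cc1ccc(O)cc1O | starting material
6 | 2,4-bis(benzyloxy)benzaldehyde | O=Cc1ccc(OCc2ccccc2)cc1OCc1ccccc1 | intermediate
7 | 2,4-bis(benzyloxy)phenyl formate (formed in situ) | O=COc1ccc(OCc2ccccc2)cc1OCc1ccccc1 | intermediate
8 | 2,4-bis(benzyloxy)phenol | Oc1ccc(OCc2ccccc2)cc1OCc1ccccc1 | intermediate
9 | 2,4-bis(benzyloxy)-1-(methoxymethoxy)benzene | COCOc1ccc(OCc2ccccc2)cc1OCc1ccccc1 | intermediate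
10 | 1,5-bis(benzyloxy)-2-bromo-4-(methoxymethoxy)benzene | COCOc1cc(Br)c(OCc2ccccc2)cc1OCc1ccccc1 | intermediate
11 | [2,4-bis(benzyloxy)-5-(methoxymethoxy)phenyl]lithium (formed in situ) | [Li]c1cc(OCOC)c(OCc2ccccc2)cc1OCc1ccccc1 | intermediate
12 | 2,4-bis(benzyloxy)-5-(methoxymethoxy)benzaldehyde | O=Cc1cc(OCOC)c(OCc2ccccc2)cc1OCc1ccccc1 | intermediate
13 | racemic 3-[2,4-bis(benzyloxy)-5-(methoxymethoxy)phenyl]-3-hydroxy-1-[7-hydroxy-5-(methoxymethoxy)-2,2-dimethylchroman-8-yl]propan-1-one (formed in situ) | O=C(CC(O)c1cc(OCOC)c(OCc2ccccc2)cc1OCc1ccccc1)c1c(O)cc(OCOC)c2CCC(C)(C)Oc12 | intermediate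
14 | (E)-3-[2,4-bis(benzyloxy)-5-(methoxymethoxy)phenyl]-1-[7-hydroxy-5-(methoxymethoxy)-2,2-dimethylchroman-8-yl]prop-2-en-1-one | O=C(/C=C/c1cc(OCOC)c(OCc2ccccc2)cc1OCc1ccccc1)c1c(O)cc(OCOC)c2CCC(C)(C)Oc12 | intermediate
15 | racemic 2-[2,4-bis(benzyloxy)-5-(methoxymethoxy)phenyl]-1-[7-hydroxy-5-(methoxymethoxy)-2,2-dimethylchroman-8-yl]-3,3-dimethoxypropan-1-one (formed in situ) | O=C(C(C(OC)OC)c1cc(OCOC)c(OCc2ccccc2)cc1OCc1ccccc1)c1c(O)cc(OCOC)c2CCC(C)(C)Oc12 | intermediate
16 | 2′,4′-bis(benzyloxy)-7,5′-dihydroxy-DHP-isoflavone | O=c1c(-c2cc(O)c(OCc3ccccc3)cc2OCc2ccccc2)coc2cc(O)c3CCC(C)(C)Oc3c12 | intermediate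
17 | 2′,4′-bis(benzyloxy)-7,5′-bis(methoxymethoxy)-DHP-isoflavone | O=c1c(-c2cc(OCOC)c(OCc3ccccc3)cc2OCc2ccccc2)coc2cc(OCOC)c3CCC(C)(C)Oc3c12 | intermediate
18 | 2′,4′-dihydroxy-7,5′-bis(methoxymethoxy)-DHP-isoflavone | O=c1c(-c2cc(OCOC)c(O)cc2O)coc2cc(OCOC)c3CCC(C)(C)Oc3c12 | intermediate
19 | 4′-hydroxy-7,5′-bis(methoxymethoxy)-DHP-coumaronochromone | O=c1c2c(oc3cc(O)c(OCOC)cc23)oc2cc(OCOC)c3CCC(C)(C)Oc3c12 | intermediate
20 | 4′-O-(2-methylbut-3-yn-2-yl)-7,5′-bis(methoxymethoxy)-DHP-coumaronochromone | O=c1c2c(oc3cc(OC(C)(C)C#C)c(OCOC)cc23)oc2cc(OCOC)c3CCC(C)(C)Oc3c12 | intermediate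
21 | 7,5′-bis(methoxymethoxy)-DHP-coumaronochromone with a 2,2-dimethyl-2H-pyran fused at C3′/C4′(O) | O=c1c2c(oc3c4C=CC(C)(C)Oc4c(OCOC)cc23)oc2cc(OCOC)c3CCC(C)(C)Oc3c12 | intermediate
22 | 7,5′-dihydroxy analogue of 21 | O=c1c2c(oc3c4C=CC(C)(C)Oc4c(O)cc23)oc2cc(O)c3CCC(C)(C)Oc3c12 | intermediate
23 | 7-O-allyl-5′-hydroxy analogue of 21 | O=c1c2c(oc3c4C=CC(C)(C)Oc4c(O)cc23)oc2cc(OCC=C)c3CCC(C)(C)Oc3c12 | intermediate
24 | 8-allyl-7,5′-dihydroxy analogue of 21 | O=c1c2c(oc3c4C=CC(C)(C)Oc4c(O)cc23)oc2c(CC=C)c(O)c3CCC(C)(C)Oc3c12 | intermediate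
25 | CNP0081330.0 (8-prenyl-7,5′-dihydroxy compound, achiral) | CC(C)=CCc1c(O)c2c(c3c(=O)c4c(oc13)oc1c3c(c(O)cc14)OC(C)(C)C=C3)OC(C)(C)CC2 | target

**Totals and risks**
Total step count: 19. Longest linear sequence: 16 steps (5 → 25, steps 4–19); the three-step branch 1 → 4 joins at step 9.

Most likely to fail:

Step 10 (oxidative aryl shift and cyclisation). The MOM groups may fall off early under the nitric acid that forms, and a freed ring-B phenol can be over-oxidised. Fallback: set out from chalcone 14 and cyclise it with NaOAc in refluxing EtOH (intramolecular oxa-Michael addition) to the racemic flavanone F1. Then carry out the 2,3-aryl shift with PhI(OH)OTs in refluxing MeCN (trivalent-iodine oxidation of the enol with ring-preserving aryl migration) and finish MOM cleavage with 10% HCl–MeOH. This comes back to the route at isoflavone 16.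

Step 13 (DDQ ring closure). The electron-rich 2′,4′-dihydroxy-5′-alkoxy ring may be over-oxidised, or the ring-A chroman may be dehydrogenated. Fallback: set out from the fully protected isoflavone 17 and epoxidise C2=C3 with dimethyldioxirane in acetone to the racemic 2,3-epoxide F2. Hydrogenolysis (H2, 10% Pd/C, EtOAc, NaHCO3) gives the debenzylated epoxide F3, whose 2′-OH opens the epoxide at the acetal carbon C2 to the cis-fused 3-hydroxy-2,3-dihydrocoumaronochromone F4. PPTS in toluene at 60 °C then dehydrates it (benzofuran aromatisation), which comes back to the route at 19.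

Step 17 (selective 7-O-allylation). 5′-O-allyl and bis-allyl by-products may form. Fallback: set out from diol 22 and acetylate both phenols (Ac2O, pyridine) to the diacetate F5. Cleave only the activated 7-O-acetyl (ester of the acidic phenol) with PhSH and imidazole in NMP at 0 °C to the 5′-monoacetate F6. Allylate the now unique 7-OH (allyl bromide, K2CO3, acetone) to the 7-O-allyl 5′-acetate F7. K2CO3 in MeOH then removes the acetate, which comes back to the route at 23.

**Further compounds**
F1 | step 10 | racemic 2-[2,4-bis(benzyloxy)-5-(methoxymethoxy)phenyl]-7-(methoxymethoxy)-DHP-chroman-4-one (flavanone) | O=C1CC(c2cc(OCOC)c(OCc3ccccc3)cc2OCc2ccccc2)Oc2cc(OCOC)c3CCC(C)(C)Oc3c12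
F2 | step 13 | racemic 2,3-epoxide of isoflavone 17 | O=C1c2c3OC(C)(C)CCc3c(OCOC)cc2OC2OC12c1cc(OCOC)c(OCc2ccccc2)cc1OCc1ccccc1
F3 | step 13 | racemic 2,3-epoxide of isoflavone 18 (2′,4′-dihydroxy) | O=C1c2c3OC(C)(C)CCc3c(OCOC)cc2OC2OC12c1cc(OCOC)c(O)cc1O
F4 | step 13 | racemic cis-fused 3,4′-dihydroxy-7,5′-bis(methoxymethoxy)-2,3-dihydro-DHP-coumaronochromone | O=C1c2c3OC(C)(C)CCc3c(OCOC)cc2OC2Oc3cc(O)c(OCOC)cc3C12O
F5 | step 17 | 7,5′-di-O-acetate of 22 | O=c1c2c(oc3c4C=CC(C)(C)Oc4c(OC(C)=O)cc23)oc2cc(OC(C)=O)c3CCC(C)(C)Oc3c12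
F6 | step 17 | 5′-O-acetate of 22 (7-OH free) | O=c1c2c(oc3c4C=CC(C)(C)Oc4c(OC(C)=O)cc23)oc2cc(O)c3CCC(C)(C)Oc3c12
F7 | step 17 | 7-O-allyl 5′-O-acetate of 22 | O=c1c2c(oc3c4C=CC(C)(C)Oc4c(OC(C)=O)cc23)oc2cc(OCC=C)c3CCC(C)(C)Oc3c12
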